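(Readings and results were computed on assumed constants; noise was put on by code.)

Substrate cannot react without partner. So when substrate stops falling with substrate still present, I suspect the partner charge as the limiting reagent.

| flask | substrate | partner | remark | time |
|---|---|---|---|---|
| Tuesday's | 0.10 M | 0.080 M | run made earlier |  |
| Friday's | 0.10 M | 0.19 M | run made earlier |  |
| Sunday's | 0.10 M | 0.37 M | run made earlier |  |
| south-east | 0.10 M | 0.100 M |  | 4.0 h |
| south-west | 0.10 M | 0.400 M |  | 4.0 h |
| south | 0.10 M | 0.150 M |  | 4.0 h |

| run | time / min | mono adduct / % | substrate / % |
|---|---|---|---|
| Tuesday's | 15.0 | 10.4 | 68.6 |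
| Tuesday's | 40.0 | 5.7 | 62.5 |
| Tuesday's | 80.0 | 1.8 | 62.3 |
| Tuesday's | 120 | 1.6 | 62.1 |
| Friday's | 15.0 | 9.1 | 35.7 |
| Friday's | 40.0 | 3.4 | 23.1 |
| Friday's | 80.0 | 2.0 | 16.9 |
| Friday's | 120 | 1.2 | 15.7 |
| Sunday's | 15.0 | 2.9 | 10.1 |
| Sunday's | 40.0 | 0 | 1.8 |
| Sunday's | 80.0 | 0.2 | 0 |
| Sunday's | 120 | 0.4 | 0 |

(standard deviation of a reading: 0.5 percentage points)

In Tuesday's flask substrate moves by 0.2 percentage points between 80.0 min and 120 min, less than the scatter of 0.5 points, yet 62.1% remains. Friday's flask reads 15.7% at its last reading.

Dividing partner charged by substrate lost gives 2.11 for Tuesday's flask and 2.25 for Friday's. Their mean, 2.18, is what I call the partner price: moles of partner charged per mole of substrate lost.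

At 0.10 M of substrate, the price asks for 0.218 M of partner. Sunday's flask has more than that, and its substrate reads 0% at 80.0 min.

* which of these holds the largest part of the substrate at the end of south-east (substrate / double product / other mono adduct / mono adduct)
* which of these holds the largest part of the substrate at the end of south-west (substrate / double product / other mono adduct / mono adduct)
* which of these holds the largest part of the substrate at the end of south (substrate / double product / other mono adduct / mono adduct)
* how much mono adduct is there at the end of south, in percent of the substrate charged

South-west also has more, so I expect its substrate to go. South-east and south have less, so substrate should remain. For these two flasks, at the price, I reckon the fraction of substrate left as one minus partner charged over price times substrate charged. That gives 54.2% for south-east and 31.3% for south. These readings list no double product, so the price tells me what leaves, not where it goes.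

The forecast has about 54 percent of substrate left in south-east and about 32 percent in south, the second not quite my figure. It names substrate for south-east, double product for south-west and double product for south, with 1.5% of mono adduct in south, holding that “nearly everything goes through to the double product”.

    substrate + partner ⇌ mono adduct (K = 8.00 M⁻¹, k = 0.0120 M⁻¹ s⁻¹)
    partner + mono adduct → double product (k = 0.00490 M⁻¹ s⁻¹)
    partner + other mono adduct → double product (k = 1.60 × 10⁻⁴ M⁻¹ s⁻¹)
    partner + mono adduct → over-reaction product (k = 0.0340 M⁻¹ s⁻¹)
    substrate + partner → other mono adduct (k = 9.60 × 10⁻⁴ M⁻¹ s⁻¹)
    partner → decomposed reagent (k = 7.40 × 10⁻⁵ s⁻¹)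

South ends with 0.560% of mono adduct, and of the 4 species asked about, substrate holds most, at 29.2%. The same question gives substrate for south-east and double product for south-west. South also holds 52.8% of over-reaction product, against 7.82% of double product. The partner price of south comes to 2.12. For a neighbouring flask, south with 0.25 M of substrate, the price reckons 72.5% of substrate left, and that flask holds 68.1% of substrate.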